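**Strategy.** The target is cut across the seven-membered ring at C5–C6 and at the ring-fusion bond C3a–C8a (azulene numbering). This gives a three-carbon oxyallyl unit C3a–C4–C5, whose central carbon carries the anisoate oxygen, and a four-carbon diene C6–C7–C8–C8a. The key step exploits the C3(OH)–C3a–C4(O) array: an epoxy enol silane opens at C3a and undergoes an intramolecular (4+3) cycloaddition with a tethered diene. This closes both rings, sets C3a and the quaternary C8a, and unveils the C3 carbinol and a C4 ketone. The precursor is an open-chain (E)-2-methyl-1,3-diene linked through a CH(OAc)–CH2 tether to a trisubstituted oxirane bearing a silyl enol ether. The cycloadduct's C7=C8 alkene is later transposed to C6=C7 as the C6 methyl is installed.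

Key step: step 9

Remark on numbering: ring positions are cited in azulene numbering. The five-membered ring is C1–C2–C3–C3a–C8a and the seven-membered ring is C3a–C4–C5–C6–C7–C8–C8a. OAc sits on C1, OH and isopropyl on C3, the anisoate on C4, and methyl groups on C6 and C8a.

Assumption: in step 2 the (S)-configured phosphoric acid is taken to deliver the (4S)-alcohol by analogy with aryl and alkenyl aldehydes; if the sense proves opposite, the antipodal acid is used.

Step 1
Reactants: 1 acrolein; 2 2-(triphenyl-λ5-phosphanylidene)propanal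
Product: 3 (2E)-2-methylpenta-2,4-dienal
Conditions: 1 (3 equiv), toluene, sealed tube, 80 °C; distillation
Reagents that add atoms: none
Why: Wittig olefination with a stabilised ylide should give the (E)-trisubstituted enal, and the ylide should react faster with unhindered acrolein than with the α-branched product.

Step 2
Reactants: 3 (2E)-2-methylpenta-2,4-dienal; 4 allenylboronic acid pinacol ester
Product: 5 (4S,5E)-5-methylocta-5,7-dien-1-yn-4-ol
Conditions: (S)-3,3′-bis(2,4,6-triisopropylphenyl)-1,1′-binaphthyl-2,2′-diyl hydrogen phosphate (5 mol%), 4 Å MS, toluene, −20 °C; aqueous work-up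
Reagents that add atoms: none
Why: Chiral Brønsted acid-catalysed propargylboration (SE2′ addition of the allenylboronate through a closed six-membered transition state) should set the carbinol centre (future C1) by catalyst-controlled face selection.

Step 3
Reactants: 5 (4S,5E)-5-methylocta-5,7-dien-1-yn-4-ol
Product: 7 (6S,7E)-7-methyl-2-oxodeca-7,9-dien-3-yn-6-yl acetate, via dilithium alkoxide acetylide 6 (not isolated)
Conditions: n-BuLi (2.1 equiv), THF, −78 °C; MeC(O)N(OMe)Me (1.1 equiv), −78 → 0 °C; Ac2O (2 equiv), 0 °C; aq NH4Cl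
Reagents that add atoms: N-methoxy-N-methylacetamide, CC(=O)N(C)OC; acetic anhydride, CC(=O)OC(C)=O
Why: The acetylide is C-acylated by the Weinreb amide (the stable tetrahedral adduct prevents over-addition) and the alkoxide is then O-acetylated, so the ynone and the final C1 acetate are installed in one operation without touching the stereocentre.

Step 4
Reactants: 7 (6S,7E)-7-methyl-2-oxodeca-7,9-dien-3-yn-6-yl acetate
Product: 8 (3E,6S,7E)-7-methyl-2-oxo-4-(propan-2-yl)deca-3,7,9-trien-6-yl acetate
Conditions: i-PrMgCl (2.0 equiv), CuBr·SMe2 (1.0 equiv), THF, −78 °C; MeOH then aq NH4Cl at −78 °C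
Reagents that add atoms: isopropylmagnesium chloride, CC(C)[Mg]Cl
Why: Conjugate addition of an organocuprate to the ynone (syn-carbocupration) places isopropyl and hydrogen cis, so acetyl ends trans to isopropyl, which is also the thermodynamically preferred enone geometry.

Step 5
Reactants: 8 (3E,6S,7E)-7-methyl-2-oxo-4-(propan-2-yl)deca-3,7,9-trien-6-yl acetate
Product: 9 (2S,3E,6S,7E)-2-hydroxy-7-methyl-4-(propan-2-yl)deca-3,7,9-trien-6-yl acetate
Conditions: (R)-2-methyl-CBS-oxazaborolidine (0.2 equiv), catecholborane (1.5 equiv), toluene, −78 °C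
Reagents that add atoms: none
Why: In this Corey–Bakshi–Shibata reduction the alkenyl residue acts as the large group, so the (R)-oxazaborolidine should give the (2S)-allylic alcohol, and catecholborane at low temperature leaves the diene and acetate alone.

Step 6
Reactants: 9 (2S,3E,6S,7E)-2-hydroxy-7-methyl-4-(propan-2-yl)deca-3,7,9-trien-6-yl acetate
Product: 10 (2S,3E)-1-{(2R,3R)-3-[(1S)-1-hydroxyethyl]-2-(propan-2-yl)oxiran-2-yl}-3-methylhexa-3,5-dien-2-yl acetate
Conditions: Ti(OiPr)4 (1.0 equiv), t-BuOOH (2 equiv, decane), 4 Å MS, CH2Cl2, −20 °C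
Reagents that add atoms: tert-butyl hydroperoxide, CC(C)(C)OO
Why: Hydroxyl-directed epoxidation delivers oxygen syn to the hydroxyl in the A(1,3)-strain-minimised rotamer (threo, because C5 is cis to the carbinol carbon), which sets both oxirane carbons, and the metal-bound peroxide leaves the unactivated diene untouched.

Step 7
Reactants: 10 (2S,3E)-1-{(2R,3R)-3-[(1S)-1-hydroxyethyl]-2-(propan-2-yl)oxiran-2-yl}-3-methylhexa-3,5-dien-2-yl acetate
Product: 11 (2S,3E)-1-[(2R,3S)-3-acetyl-2-(propan-2-yl)oxiran-2-yl]-3-methylhexa-3,5-dien-2-yl acetate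
Conditions: Dess–Martin periodinane, NaHCO3, CH2Cl2, 0 °C → rt
Reagents that add atoms: none
Why: Buffered Dess–Martin oxidation removes the relay carbinol stereocentre and gives the α,β-epoxy methyl ketone without opening the oxirane.

Step 8
Reactants: 11 (2S,3E)-1-[(2R,3S)-3-acetyl-2-(propan-2-yl)oxiran-2-yl]-3-methylhexa-3,5-dien-2-yl acetate
Product: 12 (2S,3E)-3-methyl-1-{(2R,3S)-2-(propan-2-yl)-3-[1-(triethylsilyloxy)ethenyl]oxiran-2-yl}hexa-3,5-dien-2-yl acetate
Conditions: Et3SiOTf (1.2 equiv), Et3N (2 equiv), CH2Cl2, −78 → 0 °C; chromatography on Et3N-deactivated silica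
Reagents that add atoms: triethylsilyl trifluoromethanesulfonate, CC[Si](CC)(CC)OS(=O)(=O)C(F)(F)F
Why: Soft enolisation and O-silylation of the methyl ketone (silyl enol ether formation) can occur only towards the methyl group, and the amine-buffered medium leaves the acetate and oxirane intact.

Step 9
Reactants: 12 (2S,3E)-3-methyl-1-{(2R,3S)-2-(propan-2-yl)-3-[1-(triethylsilyloxy)ethenyl]oxiran-2-yl}hexa-3,5-dien-2-yl acetate
Product: 14 (1S,3R,3aR,8aR)-3-hydroxy-8a-methyl-4-oxo-3-(propan-2-yl)-1,2,3,3a,4,5,6,8a-octahydroazulen-1-yl acetate, via triethylsilyl ether cycloadduct 13 (not isolated)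
Conditions: Et3SiOTf (0.2 equiv), CH2Cl2 (0.01 M), −78 °C; then HF·pyridine, THF, 0 °C
Reagents that add atoms: none
Why: Et3SiOTf silylates the oxirane oxygen, the diene terminus C8a attacks the oxirane carbon C3a from the face opposite the breaking C–O bond, and the emerging 2-silyloxyallyl cation closes through its CH2 terminus (C5) onto the distal diene carbon C6; loss of the silyl group from the oxocarbenium ion returns the catalyst and leaves the C4 ketone and the C3 silyl ether, which HF then cleaves. The closest known reaction type is the silyl-triflate-catalysed intramolecular (4+3) cycloaddition of epoxy enol silanes with tethered dienes, a variant of the oxyallyl cation (4+3) cycloaddition. The five-membered ring closes 5-exo-trig with respect to the C8a=C8 bond (endo-mode opening of the oxirane, both oxirane carbons lying in the new ring), and the seven-membered ring closes as the 4C+3C cycloaddition, suprafacial on both partners. C3a is set by inversion at the oxirane carbon, C3 keeps the configuration of the oxirane, and C8a is set relative to C3a by the extended transition state in which the tether sits on the outside of both the (E)-diene terminus and the allyl terminus, which should put H-3a and the 8a-methyl on opposite faces (trans fusion). The step needs C–O cleavage at C3a and not at the tertiary C3, which the enol silane secures by allyl stabilisation, and it needs the (4+3) mode over (3+2) closure or simple alkylation, which the unsubstituted diene terminus, the short tether and high dilution favour. The dienylic acetate only has to stay un-ionised at −78 °C, where the oxirane is the more basic site.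

Step 10
Reactants: 14 (1S,3R,3aR,8aR)-3-hydroxy-8a-methyl-4-oxo-3-(propan-2-yl)-1,2,3,3a,4,5,6,8a-octahydroazulen-1-yl acetate
Product: 15 (1S,3R,3aS,4S,8aR)-3,4-dihydroxy-8a-methyl-3-(propan-2-yl)-1,2,3,3a,4,5,6,8a-octahydroazulen-1-yl acetate
Conditions: Me4NBH(OAc)3, MeCN/AcOH (1:1), −20 °C
Reagents that add atoms: none
Why: In this Evans–Saksena hydroxyl-directed reduction the C3 alkoxyborohydride delivers hydride intramolecularly to the C4 carbonyl from the face of the C3–O bond, which should give the 1,3-anti diol with the C4 hydroxyl cis to H-3a.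

Step 11
Reactants: 15 (1S,3R,3aS,4S,8aR)-3,4-dihydroxy-8a-methyl-3-(propan-2-yl)-1,2,3,3a,4,5,6,8a-octahydroazulen-1-yl acetate; 16 4-methoxybenzoyl chloride
Product: 17 (1S,3R,3aS,4S,8aR)-1-acetoxy-3-hydroxy-8a-methyl-3-(propan-2-yl)-1,2,3,3a,4,5,6,8a-octahydroazulen-4-yl 4-methoxybenzoate
Conditions: DMAP (0.2 equiv), Et3N, CH2Cl2, rt
Reagents that add atoms: none
Why: DMAP-catalysed acylation should esterify the only secondary hydroxyl, the tertiary C3 hydroxyl being too hindered to react.

Step 12
Reactants: 17 (1S,3R,3aS,4S,8aR)-1-acetoxy-3-hydroxy-8a-methyl-3-(propan-2-yl)-1,2,3,3a,4,5,6,8a-octahydroazulen-4-yl 4-methoxybenzoate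
Product: 18 (1S,3R,3aS,4S,8aR)-1-acetoxy-3-hydroxy-8a-methyl-6-oxo-3-(propan-2-yl)-1,2,3,3a,4,5,6,8a-octahydroazulen-4-yl 4-methoxybenzoate
Conditions: Rh2(cap)4 (dirhodium tetracaprolactamate, 1 mol%), t-BuOOH (70% aq, 5 equiv), 1,2-dichloroethane, 40 °C, no base
Reagents that add atoms: tert-butyl hydroperoxide, CC(C)(C)OO
Why: Allylic C–H oxidation by peroxy radicals can abstract only at C6, the one allylic methylene (C8a is quaternary), and oxygenation at the less hindered allyl terminus should give the C6 enone under base-free conditions that spare the β-acyloxy ketone.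

Step 13
Reactants: 18 (1S,3R,3aS,4S,8aR)-1-acetoxy-3-hydroxy-8a-methyl-6-oxo-3-(propan-2-yl)-1,2,3,3a,4,5,6,8a-octahydroazulen-4-yl 4-methoxybenzoate
Product: 20 (1S,3R,3aS,4S,8aR)-1-acetoxy-3-hydroxy-8a-methyl-3-(propan-2-yl)-6-[(trifluoromethanesulfonyl)oxy]-1,2,3,3a,4,5,8,8a-octahydroazulen-4-yl 4-methoxybenzoate, via lithium enolate 19 (not isolated)
Conditions: LiBH(s-Bu)3 (1.2 equiv), THF, −78 °C; PhNTf2, −78 → 0 °C; aq NH4Cl
Reagents that add atoms: N-phenylbis(trifluoromethanesulfonimide), O=S(=O)(N(c1ccccc1)S(=O)(=O)C(F)(F)F)C(F)(F)F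
Why: Conjugate hydride addition gives the C6–C7 enolate regiospecifically and O-sulfonylation traps it (reductive enol triflate formation), which fixes the alkene position and avoids an enolate towards C5 that could expel the anisoate.

Step 14
Reactants: 20 (1S,3R,3aS,4S,8aR)-1-acetoxy-3-hydroxy-8a-methyl-3-(propan-2-yl)-6-[(trifluoromethanesulfonyl)oxy]-1,2,3,3a,4,5,8,8a-octahydroazulen-4-yl 4-methoxybenzoate
Product: 21 (1S,3R,3aS,4S,8aR)-1-acetoxy-3-hydroxy-6,8a-dimethyl-3-(propan-2-yl)-1,2,3,3a,4,5,8,8a-octahydroazulen-4-yl 4-methoxybenzoate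
Conditions: MeZnCl (3 equiv), Pd(PPh3)4 (5 mol%), THF, rt → 50 °C
Reagents that add atoms: methylzinc chloride, C[Zn]Cl
Why: Negishi cross-coupling of the enol triflate installs the C6 methyl with the C6=C7 alkene in place, and the mild organozinc should tolerate both esters and the tertiary alcohol.

**Compound list**

1 | acrolein | C=CC=O | starting material
2 | 2-(triphenyl-λ5-phosphanylidene)propanal | CC(C=O)=P(c1ccccc1)(c1ccccc1)c1ccccc1 | starting material
3 | (2E)-2-methylpenta-2,4-dienal | O=C/C(C)=C/C=C | intermediate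
4 | allenylboronic acid pinacol ester | C=C=CB1OC(C)(C)C(C)(C)O1 | starting material
5 | (4S,5E)-5-methylocta-5,7-dien-1-yn-4-ol | C#CC[C@H](O)/C(C)=C/C=C | intermediate
6 | dilithium salt of 5 (lithium alkoxide, lithium acetylide) | [Li]C#CC[C@H](O[Li])/C(C)=C/C=C | intermediate
7 | (6S,7E)-7-methyl-2-oxodeca-7,9-dien-3-yn-6-yl acetate | CC(=O)C#CC[C@H](OC(C)=O)/C(C)=C/C=C | intermediate
8 | (3E,6S,7E)-7-methyl-2-oxo-4-(propan-2-yl)deca-3,7,9-trien-6-yl acetate (acetyl trans to isopropyl) | CC(=O)/C=C(/C(C)C)C[C@H](OC(C)=O)/C(C)=C/C=C | intermediate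
9 | (2S,3E,6S,7E)-2-hydroxy-7-methyl-4-(propan-2-yl)deca-3,7,9-trien-6-yl acetate | C[C@H](O)/C=C(/C(C)C)C[C@H](OC(C)=O)/C(C)=C/C=C | intermediate
10 | (2S,3E)-1-{(2R,3R)-3-[(1S)-1-hydroxyethyl]-2-(propan-2-yl)oxiran-2-yl}-3-methylhexa-3,5-dien-2-yl acetate (threo epoxy alcohol) | C[C@H](O)[C@H]1O[C@@]1(C(C)C)C[C@H](OC(C)=O)/C(C)=C/C=C | intermediate
11 | (2S,3E)-1-[(2R,3S)-3-acetyl-2-(propan-2-yl)oxiran-2-yl]-3-methylhexa-3,5-dien-2-yl acetate | CC(=O)[C@H]1O[C@@]1(C(C)C)C[C@H](OC(C)=O)/C(C)=C/C=C | intermediate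
12 | (2S,3E)-3-methyl-1-{(2R,3S)-2-(propan-2-yl)-3-[1-(triethylsilyloxy)ethenyl]oxiran-2-yl}hexa-3,5-dien-2-yl acetate | C=C(O[Si](CC)(CC)CC)[C@H]1O[C@@]1(C(C)C)C[C@H](OC(C)=O)/C(C)=C/C=C | intermediate
13 | (1S,3R,3aR,8aR)-8a-methyl-4-oxo-3-(propan-2-yl)-3-(triethylsilyloxy)-1,2,3,3a,4,5,6,8a-octahydroazulen-1-yl acetate (trans-fused) | O=C2CCC=C[C@@]3(C)[C@@H](OC(C)=O)C[C@@](O[Si](CC)(CC)CC)(C(C)C)[C@H]23 | intermediate
14 | (1S,3R,3aR,8aR)-3-hydroxy-8a-methyl-4-oxo-3-(propan-2-yl)-1,2,3,3a,4,5,6,8a-octahydroazulen-1-yl acetate (trans-fused) | O=C2CCC=C[C@@]3(C)[C@@H](OC(C)=O)C[C@@](O)(C(C)C)[C@H]23 | intermediate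
15 | (1S,3R,3aS,4S,8aR)-3,4-dihydroxy-8a-methyl-3-(propan-2-yl)-1,2,3,3a,4,5,6,8a-octahydroazulen-1-yl acetate | O[C@H]2CCC=C[C@@]3(C)[C@@H](OC(C)=O)C[C@@](O)(C(C)C)[C@H]23 | intermediate
16 | 4-methoxybenzoyl chloride | COc1ccc(cc1)C(Cl)=O | starting material
17 | (1S,3R,3aS,4S,8aR)-1-acetoxy-3-hydroxy-8a-methyl-3-(propan-2-yl)-1,2,3,3a,4,5,6,8a-octahydroazulen-4-yl 4-methoxybenzoate | COc1ccc(C(=O)O[C@H]2CCC=C[C@@]3(C)[C@@H](OC(C)=O)C[C@@](O)(C(C)C)[C@H]23)cc1 | intermediate
18 | (1S,3R,3aS,4S,8aR)-1-acetoxy-3-hydroxy-8a-methyl-6-oxo-3-(propan-2-yl)-1,2,3,3a,4,5,6,8a-octahydroazulen-4-yl 4-methoxybenzoate | COc1ccc(C(=O)O[C@H]2CC(=O)C=C[C@@]3(C)[C@@H](OC(C)=O)C[C@@](O)(C(C)C)[C@H]23)cc1 | intermediate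
19 | lithium C6–C7 enolate of the 7,8-dihydro derivative of 18 | COc1ccc(C(=O)O[C@H]2CC(O[Li])=CC[C@@]3(C)[C@@H](OC(C)=O)C[C@@](O)(C(C)C)[C@H]23)cc1 | intermediate
20 | (1S,3R,3aS,4S,8aR)-1-acetoxy-3-hydroxy-8a-methyl-3-(propan-2-yl)-6-[(trifluoromethanesulfonyl)oxy]-1,2,3,3a,4,5,8,8a-octahydroazulen-4-yl 4-methoxybenzoate | COc1ccc(C(=O)O[C@H]2CC(OS(=O)(=O)C(F)(F)F)=CC[C@@]3(C)[C@@H](OC(C)=O)C[C@@](O)(C(C)C)[C@H]23)cc1 | intermediate
21 | (1S,3R,3aS,4S,8aR)-1-acetoxy-3-hydroxy-6,8a-dimethyl-3-(propan-2-yl)-1,2,3,3a,4,5,8,8a-octahydroazulen-4-yl 4-methoxybenzoate (CNP0171090.1) | COc1ccc(C(=O)O[C@H]2CC(C)=CC[C@@]3(C)[C@@H](OC(C)=O)C[C@@](O)(C(C)C)[C@H]23)cc1 | target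

**Totals.** Total step count: 14. Longest linear sequence: 14 steps (1 → 21).

**Steps most likely to fail**

1. Step 9 (key step). The silyl triflate may ionise the dienylic acetate in competition with oxirane activation. Closure may also run through the compact transition state and give the cis-fused ring system. The diene terminus that must become quaternary carries an inside methyl group, so its s-cis conformer is populated only reluctantly. The fallback replaces the ester at the dienylic position by a non-ionisable silyl ether, which also makes the diene more electron-rich. It sets out from 11. Enzymatic deacetylation (Candida antarctica lipase B, phosphate buffer/MTBE) should give the hydroxy epoxy ketone F1. Silylation (TBSCl, imidazole, DMF) should give the silyl ether F2. Soft enolisation (Et3SiOTf, Et3N) should give the epoxy enol silane F3. The same silyl-triflate-catalysed (4+3) cycloaddition should give the bis-silyl ether cycloadduct F4. HF·pyridine should then give the diol ketone F5, and acetylation of its only secondary hydroxyl (Ac2O, pyridine, DMAP) comes back to the route at 14.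

2. Step 4. Alkene geometry may erode because the β-cuprio enone equilibrates through its allenolate before protonation. The fallback moves the conjugate addition to an ynoate, whose vinylcopper adduct is configurationally stable at −78 °C, and proves the geometry by lactonisation. It sets out from 5. Silylation (Et3SiCl, imidazole) should give the silyl ether F6. Deprotonation and trapping (n-BuLi, then ClCO2Me) should give the ynoate F7. The cuprate from i-PrMgCl and CuBr·SMe2 at −78 °C should give the (E)-enoate F8. HF·pyridine removes the silyl group, and only the isomer with the ester cis to the CH2 group can close to the dihydropyranone F9. MeLi (1.0 equiv, −78 °C) should open it to the hydroxy enone F10 (in equilibrium with its lactol), and acetylation (Ac2O, pyridine) comes back to the route at 8.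

3. Step 13. Hydride may add 1,2 to the enone, whose β-carbon is flanked by the quaternary C8a, or may attack the two esters. The fallback separates reduction and sulfonylation and uses a neutral catalytic 1,4-hydrosilylation. It sets out from 18. Et3SiH with RhCl(PPh3)3 (1 mol%) in benzene should give the triethylsilyl enol ether F11 regiospecifically. Fluoride-mediated triflation (CsF, PhNTf2, DME, rt) then comes back to the route at 20.

**Further compounds**

F1 | step 9 | (2S,3E)-1-[(2R,3S)-3-acetyl-2-(propan-2-yl)oxiran-2-yl]-3-methylhexa-3,5-dien-2-ol | CC(=O)[C@H]1O[C@@]1(C(C)C)C[C@H](O)/C(C)=C/C=C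
F2 | step 9 | tert-butyldimethylsilyl ether of F1 | CC(=O)[C@H]1O[C@@]1(C(C)C)C[C@H](O[Si](C)(C)C(C)(C)C)/C(C)=C/C=C
F3 | step 9 | triethylsilyl enol ether of F2 | C=C(O[Si](CC)(CC)CC)[C@H]1O[C@@]1(C(C)C)C[C@H](O[Si](C)(C)C(C)(C)C)/C(C)=C/C=C
F4 | step 9 | (1S,3R,3aR,8aR)-1-(tert-butyldimethylsilyloxy)-8a-methyl-3-(propan-2-yl)-3-(triethylsilyloxy)-1,2,3,3a,5,6-hexahydroazulen-4(8aH)-one | O=C2CCC=C[C@@]3(C)[C@@H](O[Si](C)(C)C(C)(C)C)C[C@@](O[Si](CC)(CC)CC)(C(C)C)[C@H]23
F5 | step 9 | (1S,3R,3aR,8aR)-1,3-dihydroxy-8a-methyl-3-(propan-2-yl)-1,2,3,3a,5,6-hexahydroazulen-4(8aH)-one | O=C2CCC=C[C@@]3(C)[C@@H](O)C[C@@](O)(C(C)C)[C@H]23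
F6 | step 4 | triethylsilyl ether of 5 | C#CC[C@H](O[Si](CC)(CC)CC)/C(C)=C/C=C
F7 | step 4 | methyl (5S,6E)-6-methyl-5-(triethylsilyloxy)nona-6,8-dien-2-ynoate | COC(=O)C#CC[C@H](O[Si](CC)(CC)CC)/C(C)=C/C=C
F8 | step 4 | methyl (2E,5S,6E)-6-methyl-3-(propan-2-yl)-5-(triethylsilyloxy)nona-2,6,8-trienoate | COC(=O)/C=C(/C(C)C)C[C@H](O[Si](CC)(CC)CC)/C(C)=C/C=C
F9 | step 4 | (6S)-6-[(2E)-penta-2,4-dien-2-yl]-4-(propan-2-yl)-5,6-dihydro-2H-pyran-2-one | O=C1C=C(C(C)C)C[C@@H](/C(C)=C/C=C)O1
F10 | step 4 | (3E,6S,7E)-6-hydroxy-7-methyl-4-(propan-2-yl)deca-3,7,9-trien-2-one | CC(=O)/C=C(/C(C)C)C[C@H](O)/C(C)=C/C=C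
F11 | step 13 | triethylsilyl enol ether corresponding to enolate 19 | COc1ccc(C(=O)O[C@H]2CC(O[Si](CC)(CC)CC)=CC[C@@]3(C)[C@@H](OC(C)=O)C[C@@](O)(C(C)C)[C@H]23)cc1
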